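**Retrosynthetic overview**
1. No ring is built: the oxane is the γ-pyrone ring of comanic acid (1), and both benzene rings are bought.
2. Side-chain C1'–C2' bond: acyl–benzyl disconnection, 1 plus 4-(benzyloxy)benzyl chloride (2), through acid chloride 3 and benzylzinc 4, to acylpyrone 5.
3. Key disconnection, C2–aryl bond: enantioselective dearomatising conjugate arylation of 5 with arylboronic acid 6 gives dihydropyranone 7 and sets C2.
4. C6–H: hydrogenation of the ene-dione C=C of 7, with loss of both benzyl ethers, gives the 2,6-cis oxanone 8.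
5. C4–OH and C1'–OH: one double hydride reduction of 8 (axial attack at C4, chelation control at C1') gives target 9.

Assumption: 1, 2 and 6 are purchasable; atoms are numbered as in the target oxane (C2 carries the aryl group, C6 the side chain, C1' is the side-chain carbinol carbon; the target is 2R,4R,6S,1'R, all-cis on the ring and anti across C6/C1').

**Step 1**
Reactants: 1 comanic acid (4-oxo-4H-pyran-2-carboxylic acid); 2 4-(benzyloxy)benzyl chloride
Product: 5 2-{[4-(benzyloxy)phenyl]acetyl}-4H-pyran-4-one, via comanoyl chloride 3 (not isolated), via 4-(benzyloxy)benzylzinc chloride 4 (not isolated)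
Conditions: (a) 1, SOCl2, toluene, 80 °C, evaporate; (b) 2, Zn dust, LiCl, THF, 25 °C; (c) a + b, Pd(PPh3)4 (3 mol%), THF, 0 °C to rt
Reagents that add atoms: thionyl chloride ClS(Cl)=O (the Cl of 3 only); zinc [Zn] (the Zn of 4 only)
Why: Negishi acylation, in which zerovalent palladium inserts into the C–Cl bond of 3, the benzylzinc 4 transmetalates and reductive elimination gives the ketone, while the mild organozinc adds neither to the pyrone nor to the new ketone; no stereocentre is formed.

**Step 2**
Reactants: 5 2-{[4-(benzyloxy)phenyl]acetyl}-4H-pyran-4-one; 6 [4-(benzyloxy)-3-methoxyphenyl]boronic acid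
Product: 7 (2R)-2-[4-(benzyloxy)-3-methoxyphenyl]-6-{[4-(benzyloxy)phenyl]acetyl}-2,3-dihydro-4H-pyran-4-one
Conditions: Pd(OCOCF3)2 (5 mol%), (S)-4-tert-butyl-2-(pyridin-2-yl)-4,5-dihydrooxazole ((S)-t-BuPyOx, 6 mol%), NH4PF6 (30 mol%), H2O (5 equiv), 6 (2 equiv), ClCH2CH2Cl, 60 °C
Reagents that add atoms: none
Why: Proposed new method: the cationic aryl–palladium species formed from 6 and divalent palladium on the chiral pyridine–oxazoline inserts the unsubstituted C=C of the γ-pyrone, delivering aryl to the free pyrylium-like carbon (which becomes C2 of 7; the other such carbon is blocked by the acyl group and the carbon next to it would be an α-keto cation site), and water protonates the palladium enolate under base-free conditions before the ring oxygen can be eliminated, so the 6π pyrone is dearomatised and the ligand fixes the new centre as R (the (S)-ligand by analogy with chromones, its antipode if the sense proves reversed); the closest known reaction is the asymmetric Hayashi–Miyaura-type conjugate addition of arylboronic acids to chromones giving flavanones.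

**Step 3**
Reactants: 7 (2R)-2-[4-(benzyloxy)-3-methoxyphenyl]-6-{[4-(benzyloxy)phenyl]acetyl}-2,3-dihydro-4H-pyran-4-one
Product: 8 (2R,6S)-2-(4-hydroxy-3-methoxyphenyl)-6-[(4-hydroxyphenyl)acetyl]oxan-4-one
Conditions: H2 (1 atm), 10% Pd/C, EtOAc–THF, rt
Reagents that add atoms: none
Why: Heterogeneous catalytic hydrogenation adds H2 syn to the electron-poor ene-dione C=C from the face anti to the C2 aryl group, giving the 2,6-cis product (C6 S), which is also the thermodynamic epimer because C6–H is α to the acyl carbonyl and can equilibrate; the same catalyst hydrogenolyses both aryl benzyl ethers.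

**Step 4**
Reactants: 8 (2R,6S)-2-(4-hydroxy-3-methoxyphenyl)-6-[(4-hydroxyphenyl)acetyl]oxan-4-one
Product: 9 (2R,4R,6S)-2-(4-hydroxy-3-methoxyphenyl)-6-[(1R)-1-hydroxy-2-(4-hydroxyphenyl)ethyl]oxan-4-ol
Conditions: Zn(BH4)2 (4 equiv, from ZnCl2 + 2 NaBH4 in Et2O), THF–Et2O, −30 to 0 °C; aq. NH4Cl
Reagents that add atoms: none
Why: Chelation-controlled (Cram-chelate) reduction, in which zinc ties the ring oxygen to the side-chain carbonyl so hydride enters from the C6–H side and gives the 6,1'-anti carbinol (C1' R), while the unhindered ring ketone takes the small hydride axially to give the equatorial, all-cis C4 alcohol (C4 R).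

**Compound list**
1 | comanic acid (4-oxo-4H-pyran-2-carboxylic acid) | O=C(O)C1=CC(=O)C=CO1 | starting material
2 | 4-(benzyloxy)benzyl chloride | ClCc1ccc(OCc2ccccc2)cc1 | starting material
3 | comanoyl chloride (4-oxo-4H-pyran-2-carbonyl chloride) | O=C(Cl)C1=CC(=O)C=CO1 | intermediate
4 | 4-(benzyloxy)benzylzinc chloride | Cl[Zn]Cc1ccc(OCc2ccccc2)cc1 | intermediate
5 | 2-{[4-(benzyloxy)phenyl]acetyl}-4H-pyran-4-one | O=C(Cc1ccc(OCc2ccccc2)cc1)C1=CC(=O)C=CO1 | intermediate
6 | [4-(benzyloxy)-3-methoxyphenyl]boronic acid | COc1cc(B(O)O)ccc1OCc1ccccc1 | starting material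
7 | (2R)-2-[4-(benzyloxy)-3-methoxyphenyl]-6-{[4-(benzyloxy)phenyl]acetyl}-2,3-dihydro-4H-pyran-4-one | COc1cc([C@H]2CC(=O)C=C(C(=O)Cc3ccc(OCc4ccccc4)cc3)O2)ccc1OCc1ccccc1 | intermediate
8 | (2R,6S)-2-(4-hydroxy-3-methoxyphenyl)-6-[(4-hydroxyphenyl)acetyl]oxan-4-one | COc1cc([C@H]2CC(=O)C[C@@H](C(=O)Cc3ccc(O)cc3)O2)ccc1O | intermediate
9 | (2R,4R,6S)-2-(4-hydroxy-3-methoxyphenyl)-6-[(1R)-1-hydroxy-2-(4-hydroxyphenyl)ethyl]oxan-4-ol | COc1cc([C@H]2C[C@@H](O)C[C@@H]([C@H](O)Cc3ccc(O)cc3)O2)ccc1O | target

**Step count**
Total: 4 steps (step 1 is telescoped; the acid chloride and the organozinc are made and used without isolation). Longest linear sequence: 4 steps (1 → 5 → 7 → 8 → 9).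

**Steps most likely to fail, with fallbacks**

Step 2 is the riskiest. The pyrone may be too unreactive as a neutral acceptor, 7 may ring-open to the styryl triketone, and the enantioselectivity is untested. The fallback sets out from 5 and comes back at 7, and it turns the pyrone into a cation instead of carbometalating it. MeOTf (CH2Cl2, 0 °C) O-methylates the pyrone carbonyl to give 2-{[4-(benzyloxy)phenyl]acetyl}-4-methoxypyrylium trifluoromethanesulfonate F1. Zerovalent nickel (Ni(cod)2 with a chiral TADDOL-derived phosphonite, K3PO4, THF) adds oxidatively at the unsubstituted ring carbon next to oxygen, boronic acid 6 transmetalates, and reductive elimination gives (2R)-2-[4-(benzyloxy)-3-methoxyphenyl]-6-{[4-(benzyloxy)phenyl]acetyl}-4-methoxy-2H-pyran F2. This is the oxygen analogue of the nickel-catalysed enantioselective arylation of 4-methoxypyridinium and quinolinium ions. The methyl enol ether is hydrolysed at once on work-up (1 M HCl, THF, 0 °C), before the 2H-pyran can ring-open electrocyclically, to give 7.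

Step 4 is next. Chelation control at C1' and axial attack at C4 must both hold in one operation on a diphenol, and a poor ratio at either centre costs material. The fallback sets out from 8 and comes back at 9, and it replaces substrate control by catalyst control with two chemoselective reductions. Asymmetric transfer hydrogenation (RuCl(TsDPEN)(p-cymene) of whichever handedness gives the R carbinol, HCO2H–Et3N, rt) reduces only the activated α-alkoxy ketone to give (2R,6S)-2-(4-hydroxy-3-methoxyphenyl)-6-[(1R)-1-hydroxy-2-(4-hydroxyphenyl)ethyl]oxan-4-one F5. NaBH4 (MeOH, −78 °C) then reduces the ring ketone by axial attack to give 9.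

Step 3 is third. One catalyst has to reduce the ene-dione cis-selectively and remove two benzyl groups without cleaving the benzylic ring C2–O bond. The fallback sets out from 7 and comes back at 9, and it avoids hydrogen and palladium altogether. Copper hydride conjugate reduction ([(Ph3P)CuH]6 cat., PhSiH3, toluene, 0 °C) saturates the ene-dione to give (2R,6S)-2-[4-(benzyloxy)-3-methoxyphenyl]-6-{[4-(benzyloxy)phenyl]acetyl}oxan-4-one F3, with C6 settling cis through the enolate. Zn(BH4)2 as in step 4, now without free phenols, gives (2R,4R,6S)-2-[4-(benzyloxy)-3-methoxyphenyl]-6-{(1R)-2-[4-(benzyloxy)phenyl]-1-hydroxyethyl}oxan-4-ol F4. BCl3 with pentamethylbenzene (CH2Cl2, −78 °C), the conditions used to debenzylate C-aryl glycosides, removes both benzyl ethers and spares the methyl ether, giving 9.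

**Further compounds**
F1 | step 2 | 2-{[4-(benzyloxy)phenyl]acetyl}-4-methoxypyrylium trifluoromethanesulfonate | COc1cc(C(=O)Cc2ccc(OCc3ccccc3)cc2)[o+]cc1.[O-]S(=O)(=O)C(F)(F)F
F2 | step 2 | (2R)-2-[4-(benzyloxy)-3-methoxyphenyl]-6-{[4-(benzyloxy)phenyl]acetyl}-4-methoxy-2H-pyran | COc1cc([C@H]2C=C(OC)C=C(C(=O)Cc3ccc(OCc4ccccc4)cc3)O2)ccc1OCc1ccccc1
F3 | step 3 | (2R,6S)-2-[4-(benzyloxy)-3-methoxyphenyl]-6-{[4-(benzyloxy)phenyl]acetyl}oxan-4-one | COc1cc([C@H]2CC(=O)C[C@@H](C(=O)Cc3ccc(OCc4ccccc4)cc3)O2)ccc1OCc1ccccc1
F4 | step 3 | (2R,4R,6S)-2-[4-(benzyloxy)-3-methoxyphenyl]-6-{(1R)-2-[4-(benzyloxy)phenyl]-1-hydroxyethyl}oxan-4-ol | COc1cc([C@H]2C[C@@H](O)C[C@@H]([C@H](O)Cc3ccc(OCc4ccccc4)cc3)O2)ccc1OCc1ccccc1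
F5 | step 4 | (2R,6S)-2-(4-hydroxy-3-methoxyphenyl)-6-[(1R)-1-hydroxy-2-(4-hydroxyphenyl)ethyl]oxan-4-one | COc1cc([C@H]2CC(=O)C[C@@H]([C@H](O)Cc3ccc(O)cc3)O2)ccc1O
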